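**Retrosynthetic overview**
- The target is the [4+2] homodimer of one tetraene monomer; the central cyclohexene is formed last by thermal Diels–Alder dimerisation (terminal CH2=C as dienophile, terminal diene of a second molecule as diene).
- Monomer side chain: the C(CH2OH)=CH–CH=CH–C(=CH2) unit comes from a crossed aldol condensation of a ring-bound CH2CHO arm with a C11 dienal, then a hydroxyl-directed aldehyde reduction; the ring enal comes from a directed aldol condensation on the ring ketone.
- Key step: a photocatalytic acyl-radical 5-exo spirocyclisation of an aldehyde onto a tetrasubstituted cyclohexenone closes the cyclopentane, creates the quaternary spiro carbon and the adjacent CH stereocentre (used here in place of the biomimetic carbonyl-ene closure).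
- The cyclohexenone comes from cyclohexane-1,3-dione through a bicyclic vinylogous ester (Stork–Danheiser) that hides the 3-oxypropyl chain; the carbinol centre is set by Davis hydroxylation and the side-chain centre by organo-SOMO allylation.
- Ring order: cyclohexane (from the dione, with a temporary dihydropyran) → cyclopentane (radical step) → central cyclohexene (dimerisation).

Assumption: the enantiomers of the Davis oxaziridine and of the imidazolidinone catalyst are chosen empirically to give the configurations drawn (both steps are reagent-controlled).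

**Route**

Step 1
Reactants: 1 hept-6-yn-1-ol; 2 1-bromoheptane
Product: 4 tetradec-6-yn-1-ol, via dilithiated hept-6-yn-1-ol 3 (not isolated)
Conditions: n-BuLi (2.1 equiv), THF/DMPU, −78 → 0 °C; then 2, rt; H2O
Reagents that add atoms: none
Why: In the alkoxide–acetylide dianion only the soft acetylide carbon is alkylated by the primary bromide (acetylide SN2 alkylation), joining two C7 units.

Step 2
Reactants: 4 tetradec-6-yn-1-ol
Product: 5 tetradecan-1-ol
Conditions: H2 (1 atm), Pd/C, EtOAc, rt
Reagents that add atoms: none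
Why: Exhaustive heterogeneous hydrogenation of the isolated alkyne; no stereocentre is involved.

Step 3
Reactants: 5 tetradecan-1-ol
Product: 6 tetradecanoic acid
Conditions: TEMPO (10 mol%), PhI(OAc)2 (2.2 equiv), MeCN/H2O, rt
Reagents that add atoms: water, O
Why: TEMPO/BAIB oxidation of a primary alcohol through the aldehyde hydrate to the carboxylic acid.

Step 4
Reactants: 7 5-bromo-2-methylpent-2-ene; 8 (2E)-pent-2-en-4-yn-1-ol
Product: 11 (2E)-8-methyl-4-methylidenenona-2,7-dien-1-ol, via homoprenylmagnesium bromide 9 (not isolated), via dienylcopper adduct 10 (not isolated)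
Conditions: Mg, THF; CuBr (1.1 equiv), Et2O/THF, −40 °C; 8 (deprotonated by one equiv of 9), −25 °C; aq. NH4Cl
Reagents that add atoms: none
Why: Normant syn-carbocupration of the terminal alkyne puts the homoprenyl group on the internal carbon and copper on the terminus, so protonolysis gives the 2-substituted diene while the E-olefin is untouched.

Step 5
Reactants: 11 (2E)-8-methyl-4-methylidenenona-2,7-dien-1-ol
Product: 12 (2E)-8-methyl-4-methylidenenona-2,7-dienal
Conditions: MnO2, CH2Cl2, rt
Reagents that add atoms: none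
Why: Allylic MnO2 oxidation stops at the aldehyde and keeps the E geometry.

Step 6
Reactants: 13 propanal
Product: 14 (E)-N-cyclohexylpropan-1-imine
Conditions: cyclohexylamine, 0 °C; KOH pellets; distil
Reagents that add atoms: cyclohexylamine, NC1CCCCC1
Why: Simple imine condensation gives the aza-enolate precursor for the later directed aldol condensation.

Step 7
Reactants: 15 cyclohexane-1,3-dione; 16 acrolein
Product: 18 2,3,4,6,7,8-hexahydro-5H-chromen-5-one, via lactol 17 (not isolated)
Conditions: H2O, rt; concentrate; then Et3SiH, TFA, CH2Cl2, 0 °C → rt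
Reagents that add atoms: none
Why: Michael addition of the dione to acrolein gives the cyclic hemiacetal, and ionic hydrogenation (oxocarbenium reduction) turns it into the bicyclic vinylogous ester that masks both the chain oxygen and the future ring ketone.

Step 8
Reactants: 18 2,3,4,6,7,8-hexahydro-5H-chromen-5-one
Product: 20 (±)-6-methyl-2,3,4,6,7,8-hexahydro-5H-chromen-5-one, via lithium enolate 19 (not isolated)
Conditions: LDA, THF, −78 °C; MeI, −78 → −20 °C
Reagents that add atoms: iodomethane, CI
Why: Kinetic α′-deprotonation of a vinylogous ester and methylation (Stork–Danheiser alkylation); the stereocentre is racemic and is erased in the next step.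

Step 9
Reactants: 20 (±)-6-methyl-2,3,4,6,7,8-hexahydro-5H-chromen-5-one
Product: 22 (6S)-6-hydroxy-6-methyl-2,3,4,6,7,8-hexahydro-5H-chromen-5-one, via potassium enolate 21 (not isolated)
Conditions: KHMDS, THF, −78 °C; [(8,8-dichlorocamphoryl)sulfonyl]oxaziridine (antipode giving the 6S alcohol); AcOH; recrystallise
Reagents that add atoms: [(8,8-dichlorocamphoryl)sulfonyl]oxaziridine, CC1(C)C2CCC13CS(=O)(=O)N4OC34C2(Cl)Cl
Why: Davis asymmetric hydroxylation of the tetrasubstituted enolate; the chiral oxaziridine selects the enolate face and sets the tertiary carbinol (6S).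

Step 10
Reactants: 22 (6S)-6-hydroxy-6-methyl-2,3,4,6,7,8-hexahydro-5H-chromen-5-one; 23 5-bromopent-1-ene
Product: 26 (4S)-4-hydroxy-2-(3-hydroxypropyl)-4-methyl-3-(pent-4-en-1-yl)cyclohex-2-en-1-one, via pent-4-enylmagnesium bromide 24 (not isolated), via tertiary carbinol adduct 25 (not isolated)
Conditions: 23, Mg, THF; CeCl3, −78 °C, 22 (0.4 equiv relative to 24), → 0 °C; then 1 M HCl, THF, rt
Reagents that add atoms: water, O
Why: Stork–Danheiser sequence: organocerium 1,2-addition to the vinylogous ester carbonyl, then acid-mediated transposition, which opens the enol ether to the enone and the free primary alcohol without touching the carbinol centre.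

Step 11
Reactants: 26 (4S)-4-hydroxy-2-(3-hydroxypropyl)-4-methyl-3-(pent-4-en-1-yl)cyclohex-2-en-1-one; 6 tetradecanoic acid
Product: 27 3-[(3S)-3-hydroxy-3-methyl-6-oxo-2-(pent-4-en-1-yl)cyclohex-1-en-1-yl]propyl tetradecanoate
Conditions: DIC, DMAP (10 mol%), CH2Cl2, 0 °C → rt
Reagents that add atoms: none
Why: Steglich esterification acylates the unhindered primary alcohol and leaves the tertiary alcohol free.

Step 12
Reactants: 27 3-[(3S)-3-hydroxy-3-methyl-6-oxo-2-(pent-4-en-1-yl)cyclohex-1-en-1-yl]propyl tetradecanoate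
Product: 29 3-[(3S)-3-hydroxy-3-methyl-6-oxo-2-(4-oxobutyl)cyclohex-1-en-1-yl]propyl tetradecanoate, via ozonide 28 (not isolated)
Conditions: O3, CH2Cl2, −78 °C (Sudan III end point); PPh3, → rt
Reagents that add atoms: ozone, [O-][O+]=O
Why: Ozonolysis cleaves the electron-rich terminal alkene much faster than the electron-poor tetrasubstituted enone double bond.

Step 13
Reactants: 29 3-[(3S)-3-hydroxy-3-methyl-6-oxo-2-(4-oxobutyl)cyclohex-1-en-1-yl]propyl tetradecanoate; 30 allyltrimethylsilane
Product: 31 3-[(3S)-2-[(3S)-3-formylhex-5-en-1-yl]-3-hydroxy-3-methyl-6-oxocyclohex-1-en-1-yl]propyl tetradecanoate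
Conditions: 5-benzyl-2-tert-butyl-3-methylimidazolidin-4-one·TFA (20 mol%, enantiomer giving the S aldehyde), CAN (2.5 equiv), NaHCO3, H2O (2 equiv), DME, −20 °C
Reagents that add atoms: none
Why: Organo-SOMO α-allylation: the enamine radical cation is trapped by the allylsilane on the face left open by the catalyst, which sets the new α-stereocentre (S, the later side-chain-bearing ring carbon) independently of the remote carbinol.

Step 14
Reactants: 31 3-[(3S)-2-[(3S)-3-formylhex-5-en-1-yl]-3-hydroxy-3-methyl-6-oxocyclohex-1-en-1-yl]propyl tetradecanoate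
Product: 32 3-[(2S,5R,6S,10S)-6-hydroxy-6-methyl-1,9-dioxo-2-(prop-2-en-1-yl)spiro[4.5]decan-10-yl]propyl tetradecanoate
Conditions: (n-Bu4N)4[W10O32] (2 mol%), MeCN (0.02 M), 390 nm LED, 20 °C, Ar
Reagents that add atoms: none
Why: Proposed new method: photoexcited decatungstate abstracts the hydridic formyl H (polarity-matched HAT), the nucleophilic acyl radical closes 5-exo on the enone β-carbon faster than it loses CO, and back H-transfer from the reduced polyoxometalate to the α-keto radical closes the cycle (closest known chemistry: intermolecular decatungstate hydroacylation of electron-poor alkenes and tin- or thiol-mediated 5-exo acyl radical cyclisations); attack anti to the pseudo-axial C-methyl (A1,2 strain keeps the OH in the enone plane) puts the new C–C(=O) bond cis to OH (5R), and H delivery anti to that freshly formed axial bond leaves the propyl chain cis to it (10S).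

Step 15
Reactants: 32 3-[(2S,5R,6S,10S)-6-hydroxy-6-methyl-1,9-dioxo-2-(prop-2-en-1-yl)spiro[4.5]decan-10-yl]propyl tetradecanoate
Product: 33 3-[(1R,2S,5S,6S,10S)-1,6-dihydroxy-6-methyl-9-oxo-2-(prop-2-en-1-yl)spiro[4.5]decan-10-yl]propyl tetradecanoate
Conditions: Me4NBH(OAc)3 (5 equiv), MeCN/AcOH (1:1), −20 °C
Reagents that add atoms: none
Why: Evans–Saksena hydroxyl-directed reduction: the tertiary alkoxyborohydride delivers hydride intramolecularly to the cyclopentanone face on its own side (anti to the allyl group), giving the 1R carbinol cis to allyl, while the cyclohexanone, which has no β-hydroxyl, is not reduced.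

Step 16
Reactants: 33 3-[(1R,2S,5S,6S,10S)-1,6-dihydroxy-6-methyl-9-oxo-2-(prop-2-en-1-yl)spiro[4.5]decan-10-yl]propyl tetradecanoate; 14 (E)-N-cyclohexylpropan-1-imine
Product: 36 3-[(1R,2S,5S,6S,9Z,10R)-1,6-dihydroxy-6-methyl-9-(1-oxopropan-2-ylidene)-2-(prop-2-en-1-yl)spiro[4.5]decan-10-yl]propyl tetradecanoate, via lithiated imine 34 (not isolated), via beta-hydroxy imine 35 (not isolated)
Conditions: 14, LDA, THF, −78 °C; CeCl3; 33, −78 → −40 °C (5 equiv aza-enolate); then aq. oxalic acid, THF, rt → 40 °C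
Reagents that add atoms: water, O
Why: Wittig directed aldol condensation: the cerium aza-enolate adds to the only ketone (ketone over ester, enolisation suppressed), and acid hydrolysis with dehydration gives the tetrasubstituted enal as the thermodynamic Z isomer, because CHO is smaller than CH3 and sits cis to the substituted ring carbon (A1,3 strain).

Step 17
Reactants: 36 3-[(1R,2S,5S,6S,9Z,10R)-1,6-dihydroxy-6-methyl-9-(1-oxopropan-2-ylidene)-2-(prop-2-en-1-yl)spiro[4.5]decan-10-yl]propyl tetradecanoate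
Product: 38 cis-fused lactol of the 2-(2-oxoethyl) analogue of 36 (anomeric mixture), via ozonide 37 (not isolated)
Conditions: O3, CH2Cl2, −78 °C (Sudan III end point); PPh3, → rt
Reagents that add atoms: ozone, [O-][O+]=O
Why: Ozonolysis takes the terminal allyl alkene in preference to the conjugated tetrasubstituted enal, and the new aldehyde is caught as a five-membered lactol by the cis secondary hydroxyl.

Step 18
Reactants: 38 cis-fused lactol of the 2-(2-oxoethyl) analogue of 36; 12 (2E)-8-methyl-4-methylidenenona-2,7-dienal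
Product: 39 3-[(1R,2S,5S,6S,9Z,10R)-1,6-dihydroxy-6-methyl-2-[(2E,4E)-10-methyl-6-methylidene-1-oxoundeca-2,4,9-trien-2-yl]-9-(1-oxopropan-2-ylidene)spiro[4.5]decan-10-yl]propyl tetradecanoate
Conditions: 12 (3 equiv), pyrrolidine (0.3 equiv), PhCO2H (0.3 equiv), 4 Å MS, CH2Cl2, 0 °C → rt
Reagents that add atoms: none
Why: Amine-catalysed crossed aldol condensation: the enamine of the slowly released aldehyde adds to the non-enolisable dienal in excess, and E1cB dehydration gives the E-configured 2-substituted enal, which places the chain cis to the ring carbon as required.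

Step 19
Reactants: 39 3-[(1R,2S,5S,6S,9Z,10R)-1,6-dihydroxy-6-methyl-2-[(2E,4E)-10-methyl-6-methylidene-1-oxoundeca-2,4,9-trien-2-yl]-9-(1-oxopropan-2-ylidene)spiro[4.5]decan-10-yl]propyl tetradecanoate
Product: 40 3-[(1R,2S,5S,6S,9Z,10R)-1,6-dihydroxy-2-[(2E,4E)-1-hydroxy-10-methyl-6-methylideneundeca-2,4,9-trien-2-yl]-6-methyl-9-(1-oxopropan-2-ylidene)spiro[4.5]decan-10-yl]propyl tetradecanoate
Conditions: Me4NBH(OAc)3 (3 equiv), MeCN/AcOH (4:1), −30 °C; keep cold and dilute
Reagents that add atoms: none
Why: Hydroxyl-directed triacetoxyborohydride reduction: the neighbouring secondary alkoxyborohydride delivers hydride to the nearby trienal carbonyl, whereas the hindered tetrasubstituted ring enal has no hydroxyl within reach and is left intact; no stereocentre is formed.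

Step 20
Reactants: 40 3-[(1R,2S,5S,6S,9Z,10R)-1,6-dihydroxy-2-[(2E,4E)-1-hydroxy-10-methyl-6-methylideneundeca-2,4,9-trien-2-yl]-6-methyl-9-(1-oxopropan-2-ylidene)spiro[4.5]decan-10-yl]propyl tetradecanoate (2 equiv)
Product: 41 CNP0458412.1
Conditions: neat (or 2 M in PhMe), BHT (2 mol%), 70 °C, dark, Ar, 48–72 h; preparative HPLC
Reagents that add atoms: none
Why: Thermal Diels–Alder dimerisation joins the two CH2 termini (largest frontier coefficients) to give the 1,4-"para" cyclohexene, and the transition state with the long dienyl arm exo gives the trans relationship of the two polyene arms; the remote stereocentres give no facial bias, so the (R,R) cyclohexene (target) and its (S,S) diastereomer form in about equal amounts and are separated by HPLC.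

**Compound list**

1 | hept-6-yn-1-ol | C#CCCCCCO | starting material
2 | 1-bromoheptane | CCCCCCCBr | starting material
3 | dilithium hept-6-yn-1-olate-7-ide | [Li]C#CCCCCCO[Li] | intermediate
4 | tetradec-6-yn-1-ol | CCCCCCCC#CCCCCCO | intermediate
5 | tetradecan-1-ol | CCCCCCCCCCCCCCO | intermediate
6 | tetradecanoic acid | CCCCCCCCCCCCCC(=O)O | intermediate
7 | 5-bromo-2-methylpent-2-ene | CC(C)=CCCBr | starting material
8 | (2E)-pent-2-en-4-yn-1-ol | OC/C=C/C#C | starting material
9 | (4-methylpent-3-en-1-yl)magnesium bromide | CC(C)=CCC[Mg]Br | intermediate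
10 | syn-carbocupration adduct (dienylcopper, Cu cis to the homoprenyl group, magnesium alkoxide) | [Cu]/C=C(\CCC=C(C)C)/C=C/CO[Mg]Br | intermediate
11 | (2E)-8-methyl-4-methylidenenona-2,7-dien-1-ol | OC/C=C/C(=C)CCC=C(C)C | intermediate
12 | (2E)-8-methyl-4-methylidenenona-2,7-dienal | O=C/C=C/C(=C)CCC=C(C)C | intermediate
13 | propanal | CCC=O | starting material
14 | (E)-N-cyclohexylpropan-1-imine | CC/C=N/C1CCCCC1 | intermediate
15 | cyclohexane-1,3-dione | O=C1CCCC(=O)C1 | starting material
16 | acrolein | C=CC=O | starting material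
17 | (±)-2-hydroxy-2,3,4,6,7,8-hexahydro-5H-chromen-5-one | OC1CCC2=C(O1)CCCC2=O | intermediate
18 | 2,3,4,6,7,8-hexahydro-5H-chromen-5-one | O=C1CCCC2=C1CCCO2 | intermediate
19 | lithium enolate of 18 (C5–OLi, C5=C6) | [Li]OC1=CCCC2=C1CCCO2 | intermediate
20 | (±)-6-methyl-2,3,4,6,7,8-hexahydro-5H-chromen-5-one | CC1CCC2=C(CCCO2)C1=O | intermediate
21 | potassium enolate of 20 (C5–OK, C5=C6) | [K]OC1=C(C)CCC2=C1CCCO2 | intermediate
22 | (6S)-6-hydroxy-6-methyl-2,3,4,6,7,8-hexahydro-5H-chromen-5-one | C[C@]1(O)CCC2=C(CCCO2)C1=O | intermediate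
23 | 5-bromopent-1-ene | C=CCCCBr | starting material
24 | pent-4-en-1-ylmagnesium bromide | C=CCCC[Mg]Br | intermediate
25 | (6S)-6-methyl-5-(pent-4-en-1-yl)-3,4,5,6,7,8-hexahydro-2H-chromene-5,6-diol (C5 epimers, formed as its magnesium alkoxide) | C[C@]1(O)CCC2=C(CCCO2)C1(O)CCCC=C | intermediate
26 | (4S)-4-hydroxy-2-(3-hydroxypropyl)-4-methyl-3-(pent-4-en-1-yl)cyclohex-2-en-1-one | OCCCC1=C(CCCC=C)[C@@](C)(O)CCC1=O | intermediate
27 | 3-[(3S)-3-hydroxy-3-methyl-6-oxo-2-(pent-4-en-1-yl)cyclohex-1-en-1-yl]propyl tetradecanoate | CCCCCCCCCCCCCC(=O)OCCCC1=C(CCCC=C)[C@@](C)(O)CCC1=O | intermediate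
28 | secondary ozonide (1,2,4-trioxolane) of 27 | CCCCCCCCCCCCCC(=O)OCCCC1=C(CCCC2OCOO2)[C@@](C)(O)CCC1=O | intermediate
29 | 3-[(3S)-3-hydroxy-3-methyl-6-oxo-2-(4-oxobutyl)cyclohex-1-en-1-yl]propyl tetradecanoate | CCCCCCCCCCCCCC(=O)OCCCC1=C(CCCC=O)[C@@](C)(O)CCC1=O | intermediate
30 | allyltrimethylsilane | C=CC[Si](C)(C)C | starting material
31 | 3-[(3S)-2-[(3S)-3-formylhex-5-en-1-yl]-3-hydroxy-3-methyl-6-oxocyclohex-1-en-1-yl]propyl tetradecanoate | CCCCCCCCCCCCCC(=O)OCCCC1=C(CC[C@@H](CC=C)C=O)[C@@](C)(O)CCC1=O | intermediate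
32 | 3-[(2S,5R,6S,10S)-6-hydroxy-6-methyl-1,9-dioxo-2-(prop-2-en-1-yl)spiro[4.5]decan-10-yl]propyl tetradecanoate (6-OH, C1 and the propyl chain all on one face of the cyclohexane) | CCCCCCCCCCCCCC(=O)OCCC[C@@H]1C(=O)CC[C@](C)(O)[C@@]12CC[C@@H](CC=C)C2=O | intermediate
33 | 3-[(1R,2S,5S,6S,10S)-1,6-dihydroxy-6-methyl-9-oxo-2-(prop-2-en-1-yl)spiro[4.5]decan-10-yl]propyl tetradecanoate (1-OH cis to allyl) | CCCCCCCCCCCCCC(=O)OCCC[C@@H]1C(=O)CC[C@](C)(O)[C@@]12CC[C@@H](CC=C)[C@H]2O | intermediate
34 | lithium aza-enolate of 14 | CC=CN([Li])C1CCCCC1 | intermediate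
35 | 9-hydroxy-9-[1-(cyclohexylimino)propan-2-yl] adduct of 33 (new centres as mixture) | CCCCCCCCCCCCCC(=O)OCCC[C@@H]1C(O)(C(C)C=NC3CCCCC3)CC[C@](C)(O)[C@@]12CC[C@@H](CC=C)[C@H]2O | intermediate
36 | 3-[(1R,2S,5S,6S,9Z,10R)-1,6-dihydroxy-6-methyl-9-(1-oxopropan-2-ylidene)-2-(prop-2-en-1-yl)spiro[4.5]decan-10-yl]propyl tetradecanoate | CCCCCCCCCCCCCC(=O)OCCC[C@@H]1/C(=C(/C)C=O)CC[C@](C)(O)[C@@]12CC[C@@H](CC=C)[C@H]2O | intermediate
37 | secondary ozonide (1,2,4-trioxolane) of 36 | CCCCCCCCCCCCCC(=O)OCCC[C@@H]1/C(=C(/C)C=O)CC[C@](C)(O)[C@@]12CC[C@@H](CC3OCOO3)[C@H]2O | intermediate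
38 | cis-fused lactol (2-hydroxytetrahydrofuran) from the C1 hydroxyl and the C2 CH2CHO arm of the spiro core, anomeric mixture | CCCCCCCCCCCCCC(=O)OCCC[C@@H]1/C(=C(/C)C=O)CC[C@](C)(O)[C@@]12CC[C@H]3CC(O)O[C@@H]23 | intermediate
39 | 3-[(1R,2S,5S,6S,9Z,10R)-1,6-dihydroxy-6-methyl-2-[(2E,4E)-10-methyl-6-methylidene-1-oxoundeca-2,4,9-trien-2-yl]-9-(1-oxopropan-2-ylidene)spiro[4.5]decan-10-yl]propyl tetradecanoate | CCCCCCCCCCCCCC(=O)OCCC[C@@H]1/C(=C(/C)C=O)CC[C@](C)(O)[C@@]12CC[C@@H](/C(=C\C=C\C(=C)CCC=C(C)C)C=O)[C@H]2O | intermediate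
40 | 3-[(1R,2S,5S,6S,9Z,10R)-1,6-dihydroxy-2-[(2E,4E)-1-hydroxy-10-methyl-6-methylideneundeca-2,4,9-trien-2-yl]-6-methyl-9-(1-oxopropan-2-ylidene)spiro[4.5]decan-10-yl]propyl tetradecanoate (monomer) | CCCCCCCCCCCCCC(=O)OCCC[C@@H]1/C(=C(/C)C=O)CC[C@](C)(O)[C@@]12CC[C@@H](/C(=C\C=C\C(=C)CCC=C(C)C)CO)[C@H]2O | intermediate
41 | CNP0458412.1, Diels–Alder homodimer of 40: central cyclohex-3-ene with a quaternary carbon (R; homoprenyl and E-dienyl arm) next to a CH (R) whose alkenyl arm is trans to the dienyl arm, second homoprenyl on the ring alkene | CCCCCCCCCCCCCC(=O)OCCC[C@@H]1/C(=C(/C)C=O)CC[C@](C)(O)[C@@]12CC[C@@H](/C(=C\C=C\[C@@]1(CCC=C(C)C)CCC(CCC=C(C)C)=C[C@@H]1/C=C(/CO)[C@@H]1CC[C@]3([C@H](CCCOC(=O)CCCCCCCCCCCCC)/C(=C(/C)C=O)CC[C@]3(C)O)[C@@H]1O)CO)[C@H]2O | target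

**Totals**
Total step count: 20. Longest linear sequence: 14 steps (steps 7–20, from cyclohexane-1,3-dione).

**Three steps most likely to fail, with fallbacks**

Step 14 (acyl-radical spirocyclisation). The risks are slow 5-exo closure onto a tetrasubstituted enone, competing decarbonylation, and H delivery to the wrong face of the α-keto radical (C10 epimer). The fallback sets out from aldehyde 31 and comes back at diketone 32. Pinnick oxidation (NaClO2, NaH2PO4, 2-methylbut-2-ene) gives the carboxylic acid F1. Treatment with PhSeSePh and PBu3 gives the Se-phenyl selenoester F2. Slow addition of (TMS)3SiH and AIBN in benzene at 80 °C then generates the same acyl radical in a silane chain process, free of the photocatalyst, and the bulky silane delivers H to the α-keto radical to give 32.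

Step 18 (amine-catalysed crossed aldol condensation). The risks are self-condensation of the donor, conjugate addition of the enamine to the dienal, and interference by the ring enal. The fallback sets out from lactol 38 and comes back at bis-aldehyde 39. Organocatalytic α-bromination of the open aldehyde form (NBS, cat. prolinamide, CH2Cl2, −20 °C) gives the α-bromo aldehyde F3. PPh3 followed by Et3N turns it into the formyl-stabilised ylide F4. A Wittig reaction of this stabilised ylide with dienal 12 (PhMe, 50 °C) forms the same trisubstituted E-enal 39 without any enolisable aldehyde partner.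

Step 20 (Diels–Alder dimerisation). The risks are low rate with thermal decomposition of the bis-allylic alcohol, and no facial control. The fallback sets out from bis-aldehyde 39 and comes back at target 41. Compound 39 carries no free allylic alcohol and has a lower-lying LUMO, so it is dimerised first (PhMe, 90 °C, BHT, or 10 kbar at rt) to the dimeric dialdehyde F5, which is purified by HPLC. A double hydroxyl-directed reduction with Me4NBH(OAc)3 (MeCN/AcOH, −30 °C) then reduces both trienal carbonyls and gives 41.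

**Further compounds**
F1 | step 14 | (2S)-2-(prop-2-en-1-yl)-4-[(6S)-6-hydroxy-6-methyl-3-oxo-2-(3-tetradecanoyloxypropyl)cyclohex-1-en-1-yl]butanoic acid | CCCCCCCCCCCCCC(=O)OCCCC1=C(CC[C@@H](CC=C)C(=O)O)[C@@](C)(O)CCC1=O
F2 | step 14 | Se-phenyl selenoester of F1 | CCCCCCCCCCCCCC(=O)OCCCC1=C(CC[C@@H](CC=C)C(=O)[Se]c2ccccc2)[C@@](C)(O)CCC1=O
F3 | step 18 | α-bromo aldehyde from 38 (drawn in the open form, C–Br epimers) | CCCCCCCCCCCCCC(=O)OCCC[C@@H]1/C(=C(/C)C=O)CC[C@](C)(O)[C@@]12CC[C@@H](C(Br)C=O)[C@H]2O
F4 | step 18 | formyl-stabilised triphenylphosphonium ylide from F3 | CCCCCCCCCCCCCC(=O)OCCC[C@@H]1/C(=C(/C)C=O)CC[C@](C)(O)[C@@]12CC[C@@H](C(C=O)=P(c3ccccc3)(c3ccccc3)c3ccccc3)[C@H]2O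
F5 | step 20 | Diels–Alder dimer of 39 (both side-chain CH2OH groups of 41 at the aldehyde level) | CCCCCCCCCCCCCC(=O)OCCC[C@@H]1/C(=C(/C)C=O)CC[C@](C)(O)[C@@]12CC[C@@H](/C(=C\C=C\[C@@]1(CCC=C(C)C)CCC(CCC=C(C)C)=C[C@@H]1/C=C(/C=O)[C@@H]1CC[C@]3([C@H](CCCOC(=O)CCCCCCCCCCCCC)/C(=C(/C)C=O)CC[C@]3(C)O)[C@@H]1O)C=O)[C@H]2O
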